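The runs were computed with constants of no real substance, and the scatter is random.

The ratio of reagent lost to substrate reacted is the quantity reckoned here. Suppose reagent in the reaction phase decomposes in proportion to its own concentration and reacts in proportion to that times c(substrate). Each mM of substrate consumed then costs 1 + c*/c(substrate) mM of reagent, where c*, a selectivity factor with the units of concentration, is the c(substrate) at which both losses run equal. Counting the second phase and the dormant form as stores, and running until the reagent charge has reacted or decomposed, the costs sum to: charge = drop in c(substrate) + c* ln(c(substrate) at start / c(substrate) at end).

- teal: substrate 40 mM; reagent in the second phase 16 mM; run made earlier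
- flask: substrate 20 mM; reagent in the second phase 16.0 mM; time 50 min; volume of the second phase over the first 1.0
teal run (percent of the substrate charged)

| time / min | target / % | substrate / % |
|---|---|---|
| 2.50 | 6.2 | 92.9 |
| 5.00 | 11.8 | 87.0 |
| 8.00 | 16.6 | 81.9 |
| 10.0 | 17.7 | 78.7 |
| 12.0 | 18.8 | 77.1 |
| 15.0 | 19.3 | 74.8 |

(readings scatter by 0.5 percentage points)
- target and product in the second phase together at 50 min, in percent of the substrate charged
- part of the substrate charged that has reacted at 50 min
- target is meant together with its product in the second phase
- in the second phase: reagent in the second phase, product in the second phase; everything else is in the first
- charges count per volume of the first phase; a concentration in a rate is the amount of a species over the volume of its own phase; every rate counts per litre of the first phase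
- what may be going on: target <-> product in the second phase; substrate + reagent in the reaction phase -> target; reagent in the reaction phase <-> dormant form; target -> decomposed product; reagent in the reaction phase <-> reagent in the second phase; reagent in the reaction phase -> decomposed reagent
- the earlier runs hold the two phases in the same ratio of volumes as the flask asked about

In the teal run, substrate's fractional loss rate is 0.0279 /min up to 5.00 min, 0.0201 /min up to 10.0 min and 0.0102 /min up to 15.0 min. The first and last of these give an exponential decline of 0.101 /min. Continued past the last reading, that decline ends the teal run at 69.2% substrate, so the budget gives c* = 9.94 mM. One tangent step from a trial conversion of 0.5 then gives 47.8% for the flask.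

The weak link is that decline, since its first window covers the minutes when reagent is still entering the reaction phase. The two later windows give 0.136 /min, an end at 70.9%, c* = 12.7 mM, the break-even concentration, and 43.8% reacted in the flask. This reckoning gives no figure for target.

The forecast, a different reckoning, says 24% and 54%, holding that “Reagent therefore seems to go mainly by reaction”.

The flask gives 13.8% and 45.3%.

    target ⇌ product in the second phase, rate k1*([target] - [product in the second phase]/K1) per volume of the first phase (partition coefficient = 0.970, kL = 0.0100 /s)
    substrate + reagent in the reaction phase → target (k = 0.380 /M/s)
    reagent in the reaction phase ⇌ dormant form (K = 0.960, k = 0.00780 /s)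
    target → decomposed product (k = 0.00100 /s)
    reagent in the reaction phase ⇌ reagent in the second phase, rate k5*([reagent in the reaction phase] - [reagent in the second phase]/K5) per volume of the first phase (partition coefficient = 1.40, kL = 0.00470 /s)
    reagent in the reaction phase → decomposed reagent (k = 0.00430 /s)

At 50.0 min, substrate's half-life by reaction is 24 h, longer than the run, while target's half-life by decomposition is 12 min, shorter than the run. At that time the flask's substrate stands at 10.9 mM, where the c* read from the teal run puts the reagent lost at 2.16 times the substrate reacted. With 5.0 mM of substrate, the same c* gives 63.7% reacted; that flask gives 66.0%.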